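Every L charged stays counted: c(L) + c(L.J) + c(Z) + c(L.E) remains 0.25 M, and E, the smaller charge, can take at most 0.0750 M of it.

    Q ⇌ J, rate k1*(csat - [J]) (k1 = 0.033 s⁻¹, csat = 12 mM)
    L + J → L.J (k2 = 0.0039 M⁻¹ s⁻¹)
    L.J ⇌ Z (K3 = 0.54, k3 = 1.0 × 10⁻⁵ s⁻¹)
    L + E → L.E (k4 = 0.0011 M⁻¹ s⁻¹)

L 0.25 M; Q 12 mM (held); E 0.0750 M; time 4.0 h

- ash: doubling the transfer coefficient of step 1, all else as stated
- elm: doubling the saturation concentration of Q, all else as stated

- at the start none of J is dissolved
- run time (flask): 4.0 h

- amount of L.J at 4.0 h, in percent of the L charged
- the change that raises the amount of L.J at 4.0 h, in percent of the L charged most ("none" if none brings more than 2 percentage points) (ash / elm / none)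
- amount of L.J at 4.0 h, in percent of the L charged, after elm

1. Step one delivers J at up to 0.033 s⁻¹, faster than L removes it, at 9.75 × 10⁻⁴ s⁻¹ even with the full charge of L. So, past the first moments after the empty start, you can take c(J) as at least 97.1% of saturation.

2. L then loses itself to J with a pseudo-first-order constant, 0.168 h⁻¹, the product of k2 and csat.

3. First extreme: the flask without E. You reckon L.J and Z together at 49.0% of the L charged.

4. Second extreme: E takes its whole charge from L at once. Then 70.0% of L remains, and you reckon L.J and Z together at 34.3%.

5. The real flask lies between these: E does not react at once, its half-life being 0.700 h at the full charge of L. It lies nearer the low end, because at the start E takes L faster than J does, at 0.297 h⁻¹. L.J has a forward half-life of 19 h by step 3, longer than 4.0 h, so L.J loses little by that step in this time.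

6. Under elm, kJ doubles and the bounds become 51.7% and 73.9%. Under ash, c(J) has little room left above 97.1% of saturation. I choose elm.

The forecast gives y = 35% (32% to 38%), best = elm and yb = 54% (49% to 58%), holding that “Gas transfer is much faster than J is consumed”. My reckoning gives bounds on L.J and Z together, not a value of y.

The flask gives y = 35.3%, best = elm with a gain of 18 percentage points against 0.25 points for ash, and yb = 53.6%. With E charged at 0.0349 M or 0.119 M, all else held, y has moved by 5 percentage points, outside the forecast's range. In the flask, L.J and Z together stand at 38.0%, between 34.3% and 49.0%. For the same flask read at 2.5 h, kJ gives bounds of 24.0% and 34.3%, and L.J and Z together stand at 27.8%.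

(The constants were set for the occasion.)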